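**Strategy.** Everything rests on excising O1–C2(=O) of the oxolan-2-one ring as carbon dioxide: the C2–C3 bond and the O1–C5 bond are made together. The key step exploits that on the exocyclic C3=CH bond the vinylic hydrogen and C2 are cis (E-alkene), the pattern of a syn addition of H and CO2 to an aryl alkyne. Nickel-catalysed reductive hydrocarboxylation, steered by the guaiacyl ring, puts CO2 on the distal alkyne carbon (C3), and the carboxylate then displaces chloride from the future C5. Lactone ring, carbonyl group and alkene geometry arise in one operation. The precursor is an open-chain (R)-homopropargylic chloride whose stereocentre (C4) stems from an organocatalytic α-hydroxymethylation.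

Key step: step 5

Remark on numbering: the target ring is numbered O1, C2 (C=O), C3 (alkylidene carbon), C4 (stereocentre), C5 (OCH2). Compounds that deliver carbon atoms of the target are numbered as reactants.
Assumption: the sense of induction in step 1 follows the steric-shielding model of diarylprolinol silyl ethers, in which the (S)-catalyst gives (R)-aldehydes with carbon electrophiles. Hence the (R)-catalyst is used. Aldehyde 1 is taken as a catalogue compound.

Step 1
Reactants: 1 3-(3,4-dimethoxyphenyl)propanal; 2 formaldehyde (37 % in water)
Product: 3 (S)-2-(3,4-dimethoxybenzyl)-3-hydroxypropanal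
Conditions: (R)-α,α-diphenylprolinol trimethylsilyl ether (20 mol %), pH 7 phosphate buffer, toluene, rt
Reagents that add atoms: none
Why: Enamine-catalysed cross-aldol reaction (organocatalytic α-hydroxymethylation), in which the CPh2(OTMS) group of the (R)-catalyst shields one face of the E-enamine of 1, so that formaldehyde adds to the open face and sets the stereocentre as S, while the neutral buffer holds back Mannich-type dehydration.

Step 2
Reactants: 3 (S)-2-(3,4-dimethoxybenzyl)-3-hydroxypropanal; 4 dimethyl (1-diazo-2-oxopropyl)phosphonate (Bestmann–Ohira reagent)
Product: 5 (R)-2-(3,4-dimethoxybenzyl)but-3-yn-1-ol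
Conditions: K2CO3 (2 equiv), MeOH, 0 °C to rt
Reagents that add atoms: none
Why: Seyferth–Gilbert homologation in the Ohira–Bestmann variant, in which methanolysis of 4 frees the diazomethylphosphonate anion, this olefinates the aldehyde, and loss of N2 with a 1,2-hydride shift should give the alkyne faster than the α-branched aldehyde enolises, so the stereocentre is kept (the descriptor becomes R only because the priorities change).

Step 3
Reactants: 5 (R)-2-(3,4-dimethoxybenzyl)but-3-yn-1-ol
Product: 6 4-[(2R)-2-(chloromethyl)but-3-yn-1-yl]-1,2-dimethoxybenzene
Conditions: PPh3 (1.3 equiv), CCl4 (3 equiv), CH2Cl2, 40 °C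
Reagents that add atoms: carbon tetrachloride ClC(Cl)(Cl)Cl
Why: Appel reaction, in which chloride displaces the alkoxyphosphonium group at the primary carbon under neutral conditions, so the adjacent stereocentre, the terminal alkyne and the veratryl ring are not touched, and doing it before the phenol enters avoids any competition from that group.

Step 4
Reactants: 6 4-[(2R)-2-(chloromethyl)but-3-yn-1-yl]-1,2-dimethoxybenzene; 7 4-iodo-2-methoxyphenol
Product: 8 4-[(3R)-3-(chloromethyl)-4-(3,4-dimethoxyphenyl)but-1-yn-1-yl]-2-methoxyphenol
Conditions: PdCl2(PPh3)2 (2 mol %), CuI (4 mol %), Et3N, THF, rt, N2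
Reagents that add atoms: none
Why: Sonogashira coupling, which tolerates a free phenol, leaves a primary alkyl chloride alone at room temperature, and uses an amine too weak to deprotonate the propargylic stereocentre.

Step 5
Reactants: 8 4-[(3R)-3-(chloromethyl)-4-(3,4-dimethoxyphenyl)but-1-yn-1-yl]-2-methoxyphenol; 9 carbon dioxide
Product: 11 (3E,4R)-4-(3,4-dimethoxybenzyl)-3-(4-hydroxy-3-methoxybenzylidene)oxolan-2-one, via chloro carboxylate 10 (not isolated)
Conditions: NiCl2·glyme (10 mol %), bathocuproine (12 mol %), Mn powder (2 equiv), t-BuOH (3 equiv), CO2 (1 atm), DMF, 60 °C, then 80 °C; 1 M HCl work-up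
Reagents that add atoms: none
Why: Ni(0)–bathocuproine binds the alkyne of 8 and couples it oxidatively with CO2 to a five-membered oxanickelacycle in which nickel sits next to the guaiacyl ring (aryl-stabilised Ni–C bond) and the new C–C bond forms at the distal alkyne carbon, the later C3; t-BuOH cleaves the Ni–C bond with retention and Mn returns Ni(II) to Ni(0), which leaves carboxylate 10. The closest known reaction type is the nickel-catalysed reductive hydrocarboxylation of aryl alkyl alkynes with CO2, Mn and an alcohol as proton source, followed by the classical lactonisation of a γ-halo carboxylate. The only ring, the oxolan-2-one, closes by 5-exo-tet SN2 attack of a carboxylate oxygen on the CH2Cl carbon, so both lactone oxygens stem from CO2. No new stereocentre is formed: C4 is a spectator that is neither deprotonated nor metallated, and the E geometry follows from the metallacycle, which holds the incoming hydrogen (in the place of nickel) and the carboxyl group cis. The step needs regioselectivity, secured by the aryl/alkyl bias of the alkyne, and chemoselectivity for the alkyne over the C–Cl bond, secured by choosing a primary chloride, which low-valent nickel attacks only slowly without halide additives, instead of a bromide or sulfonate. The CO2 atmosphere buffers the alkoxide and phenoxide that form, which should suppress dehydrochlorination of 8 and keep the free phenol a harmless second proton source until the acidic work-up.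

**Compound list**
1 | 3-(3,4-dimethoxyphenyl)propanal | O=CCCc1ccc(OC)c(OC)c1 | starting material
2 | formaldehyde | C=O | starting material
3 | (S)-2-(3,4-dimethoxybenzyl)-3-hydroxypropanal | O=C[C@H](CO)Cc1ccc(OC)c(OC)c1 | intermediate
4 | dimethyl (1-diazo-2-oxopropyl)phosphonate | CC(=O)C(=[N+]=[N-])P(=O)(OC)OC | starting material
5 | (R)-2-(3,4-dimethoxybenzyl)but-3-yn-1-ol | C#C[C@H](CO)Cc1ccc(OC)c(OC)c1 | intermediate
6 | 4-[(2R)-2-(chloromethyl)but-3-yn-1-yl]-1,2-dimethoxybenzene | C#C[C@H](CCl)Cc1ccc(OC)c(OC)c1 | intermediate
7 | 4-iodo-2-methoxyphenol | COc1cc(I)ccc1O | starting material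
8 | 4-[(3R)-3-(chloromethyl)-4-(3,4-dimethoxyphenyl)but-1-yn-1-yl]-2-methoxyphenol | COc1cc(C#C[C@H](CCl)Cc2ccc(OC)c(OC)c2)ccc1O | intermediate
9 | carbon dioxide | O=C=O | starting material
10 | (2E)-2-[(2R)-1-chloro-3-(3,4-dimethoxyphenyl)propan-2-yl]-3-(4-hydroxy-3-methoxyphenyl)prop-2-enoic acid, formed as its manganese(II) carboxylate | COc1cc(/C=C(/C(=O)O)[C@H](CCl)Cc2ccc(OC)c(OC)c2)ccc1O | intermediate
11 | (3E,4R)-4-(3,4-dimethoxybenzyl)-3-(4-hydroxy-3-methoxybenzylidene)oxolan-2-one | COc1cc(/C=C2/C(=O)OC[C@@H]2Cc2ccc(OC)c(OC)c2)ccc1O | target

Total step count: 5. Longest linear sequence: 5 steps (1 → 3 → 5 → 6 → 8 → 11).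

**Steps most likely to fail**

Step 5.
- What may go wrong: low-valent nickel may attack the C–Cl bond before the alkyne is consumed. The branched substituent on the distal alkyne carbon may erode the regioselectivity of the oxidative coupling. The phenol may divert the catalyst towards a nickel hydride with the opposite regiochemistry.
- Fallback, setting out from 8 and coming back at 11: the vinyl–metal bond is made without a reductant.
- Copper-catalysed syn protoboration of 8 (CuCl, Xantphos and NaOt-Bu in catalytic amounts, B2pin2, MeOH, THF, rt) places copper next to the aryl ring and boron on the distal carbon. It should give the (Z)-alkenylboronate F1.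
- Copper-catalysed carboxylation of the boronate (CuI with a bisoxazoline ligand, CsF, CO2 1 atm, DMF, 90 °C) moves the alkenyl group from boron to copper with retention. CO2 inserts, and the caesium salt of 10 closes onto the CH2Cl carbon.
- The same two bonds still form in one operation, and 11 results.

Step 2.
- What may go wrong: before homologation is complete, the unprotected β-hydroxy aldehyde may fragment by retro-aldol reaction, lose water, or racemise by enolisation in carbonate and methanol.
- Fallback, setting out from 3 and coming back at 5: the hydroxyl group is masked before any base is applied.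
- TBSCl and imidazole in CH2Cl2 at 0 °C give the silyl ether aldehyde F2, in which retro-aldol cleavage is blocked and loss of the β-oxygen is much slower.
- Homologation with 4 gives the silyl ether alkyne F3, and TBAF in THF returns 5.

Step 1.
- What may go wrong: facial selectivity may be incomplete, the product may racemise when it re-forms an enamine with the catalyst, and some material may be lost to dehydration.
- Fallback, setting out from 5 of insufficient enantiomeric purity (or racemic 5 made with an achiral amine in step 1) and coming back at 5: the stereocentre is secured by biocatalysis instead of by the aldol step.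
- Pseudomonas cepacia lipase and vinyl acetate in t-BuOMe should acylate the (R)-alcohol faster. The ethynyl group takes the place of the small substituent in the empirical rule for 2-substituted 3-arylpropanols.
- The (R)-acetate F4 is separated from the residual (S)-alcohol by chromatography. K2CO3 in MeOH then returns enantioenriched 5.

**Further compounds**
F1 | step 5 | 4-[(1Z,3R)-3-(chloromethyl)-4-(3,4-dimethoxyphenyl)-2-(4,4,5,5-tetramethyl-1,3,2-dioxaborolan-2-yl)but-1-en-1-yl]-2-methoxyphenol | COc1cc(/C=C(/B2OC(C)(C)C(C)(C)O2)[C@H](CCl)Cc3ccc(OC)c(OC)c3)ccc1O
F2 | step 2 | (S)-3-[(tert-butyldimethylsilyl)oxy]-2-(3,4-dimethoxybenzyl)propanal | O=C[C@H](CO[Si](C)(C)C(C)(C)C)Cc1ccc(OC)c(OC)c1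
F3 | step 2 | (R)-tert-butyl{[2-(3,4-dimethoxybenzyl)but-3-yn-1-yl]oxy}dimethylsilane | C#C[C@H](CO[Si](C)(C)C(C)(C)C)Cc1ccc(OC)c(OC)c1
F4 | step 1 | (R)-2-(3,4-dimethoxybenzyl)but-3-yn-1-yl acetate | C#C[C@H](COC(C)=O)Cc1ccc(OC)c(OC)c1
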